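## Retrosynthetic overview

1. Target 15 comes from the bicyclic ketol 9 by end-game adjustments only: hydroxyl-directed reduction at C6, aroylation at C6, silyl-to-acetyl exchange at C2, and release of the phenol.
2. Ketol 9 comes from the linear farnesane-type trione 7 in one flask. The C1–C7 bond closes first (seven-membered ring), then the C6–C10 bond (five-membered ring), with oxygen left on C10. These are the bonds and the order presumed for the cyclisation of farnesyl diphosphate to the daucane skeleton. The polarity is inverted (Michael addition, then aldol addition) because the C2, C5 and C10 oxygens of the target make C7 and C10 electrophilic.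
3. Trione 7 comes from furan 6 by oxidative unmasking of the (Z)-enedione. Furan 6 comes from an asymmetric aldol addition of 3-methylbutan-2-one to furyl enal 3, itself made from 4,5-dimethylfurfural and propanal.
4. The aldol carbinol (C8 of 7, C2 of the daucane) is the only reagent-controlled stereocentre; C1, C5, C4 and C6 are relayed from it.

Numbering: locants for 7 and 8 follow the dodecane chain of 7 (identical with farnesane numbering). Bicycles 9–15 use daucane numbering: C1 carries the angular methyl, C4 the hydroxyl and isopropyl, C5 is the ring-fusion CH, C6–C10 complete the seven-membered ring, C8 carries the methyl. β is the face of the C1 methyl. The target is 2β-acetoxy, 4β-hydroxy, 5α-H, 6α-aroyloxy, trans-fused.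

Assumption: (+)-Ipc2BCl (from (−)-α-pinene) is taken as the antipode that sends the methyl-ketone enolate to the Si face of enal 3, giving the (S)-carbinol; if analysis of 5 shows the opposite sense, the (−)-reagent is used and nothing else changes.

## Route

Step 1
Reactants: 1 4,5-dimethylfuran-2-carbaldehyde; 2 propanal
Product: 3 (2E)-3-(4,5-dimethylfuran-2-yl)-2-methylprop-2-enal
Conditions: NaOH (0.2 equiv), EtOH/H2O, slow addition of 2, 0 → 20 °C
Reagents that add atoms: none
Why: Claisen–Schmidt crossed aldol condensation; the non-enolisable furaldehyde accepts the propanal enolate and E1cB dehydration gives the conjugated (E)-enal, with no stereocentre formed.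

Step 2
Reactants: 3 (2E)-3-(4,5-dimethylfuran-2-yl)-2-methylprop-2-enal; 4 3-methylbutan-2-one
Product: 5 (5S,6E)-7-(4,5-dimethylfuran-2-yl)-5-hydroxy-2,6-dimethylhept-6-en-3-one
Conditions: 4, (+)-Ipc2BCl, Et3N, Et2O, −78 → 0 °C; then 3, −78 → −20 °C; H2O2, MeOH, pH 7 buffer
Reagents that add atoms: none
Why: Paterson-type boron aldol addition; the ketone is enolised on its methyl side and the isopinocampheyl ligands direct the enolate to the Si face of the enal, setting the (S)-carbinol (future daucane C2).

Step 3
Reactants: 5 (5S,6E)-7-(4,5-dimethylfuran-2-yl)-5-hydroxy-2,6-dimethylhept-6-en-3-one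
Product: 6 (5S,6E)-5-(tert-butyldimethylsilyloxy)-7-(4,5-dimethylfuran-2-yl)-2,6-dimethylhept-6-en-3-one
Conditions: TBSCl, imidazole, DMF, 23 °C
Reagents that add atoms: tert-butyldimethylsilyl chloride, CC(C)(C)[Si](C)(C)Cl
Why: Standard silylation; a silyl ether is used because, unlike an acetate, it is a poor leaving group β to the ketone and so resists E1cB loss in step 5, and the stereocentre is untouched.

Step 4
Reactants: 6 (5S,6E)-5-(tert-butyldimethylsilyloxy)-7-(4,5-dimethylfuran-2-yl)-2,6-dimethylhept-6-en-3-one
Product: 7 (3Z,6E,8S)-8-(tert-butyldimethylsilyloxy)-3,7,11-trimethyldodeca-3,6-diene-2,5,10-trione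
Conditions: NBS (1.05 equiv), NaHCO3, acetone/H2O (10:1), −20 °C; cold extractive work-up, used without chromatography
Reagents that add atoms: water, O
Why: Oxidative furan ring opening (bromonium attack on the electron-rich furan, 2,5-addition of water, collapse of the bromo-hemiketal); the ring holds C2 and C5 cis, so the enedione is formed as the (Z)-isomer, and the cold buffered medium without pyridine keeps it Z.

Step 5
Reactants: 7 (3Z,6E,8S)-8-(tert-butyldimethylsilyloxy)-3,7,11-trimethyldodeca-3,6-diene-2,5,10-trione
Product: 9 (1S,2S,4S,5S)-2-(tert-butyldimethylsilyloxy)-4-hydroxydauc-7-ene-6,9-dione, via Michael adduct enolate 8 (not isolated)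
Conditions: MgBr2·OEt2 (2.5 equiv), i-Pr2NEt (3 equiv), CH2Cl2 (0.01 M), 0 → 23 °C; pH 7 buffer
Reagents that add atoms: none
Why: Proposed new method: a soft-enolisation domino in which the C1 enolate of the (Z)-enedione adds 7-endo-trig to C7 of the Mg-activated C5 enone (intramolecular Michael addition), and the C5 enolate so formed adds through C6 to the Mg-bound C10 ketone (5-exo aldol addition). The closest known reactions are tandem Michael–aldol annulations and the MgBr2·OEt2/i-Pr2NEt soft enolisation of ketones. C7 (daucane C1) is set by Felkin–Anh attack anti to the C8 silyloxy group with the C8 hydrogen turned toward the C7 methyl. C6 (daucane C5) is set by anti addition across the (E)-alkene, giving the trans fusion; this is also the expected outcome of the reversible aldol, since both ring bonds sit equatorial on the cycloheptenedione. C10 (daucane C4) is set by the six-membered Mg chelate that places the alkoxide cis to the C5 carbonyl. The competing 5-exo aldol of the C1 enolate onto C5 is reversible under these conditions and drains into the chelated bicyclic aldolate.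

Step 6
Reactants: 9 (1S,2S,4S,5S)-2-(tert-butyldimethylsilyloxy)-4-hydroxydauc-7-ene-6,9-dione
Product: 10 (1S,2S,4S,5R,6R)-2-(tert-butyldimethylsilyloxy)-4,6-dihydroxydauc-7-en-9-one
Conditions: Me4NBH(OAc)3, MeCN/AcOH (1:1), −20 → 0 °C
Reagents that add atoms: none
Why: Evans–Saksena hydroxyl-directed reduction; the C4 tertiary hydroxyl exchanges onto boron and delivers hydride to the β-face of the C6 carbonyl, giving the 6α-alcohol, while the C9 enone carbonyl has no hydroxyl within reach and is not reduced by this mild hydride.

Step 7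
Reactants: 10 (1S,2S,4S,5R,6R)-2-(tert-butyldimethylsilyloxy)-4,6-dihydroxydauc-7-en-9-one; 11 4-acetoxybenzoic acid
Product: 12 (1S,2S,4S,5R,6R)-6-(4-acetoxybenzoyloxy)-2-(tert-butyldimethylsilyloxy)-4-hydroxydauc-7-en-9-one
Conditions: N,N′-diisopropylcarbodiimide, DMAP (0.2 equiv), CH2Cl2, 0 → 23 °C
Reagents that add atoms: none
Why: Steglich esterification; only the secondary allylic C6 hydroxyl is acylated (the tertiary C4 hydroxyl is inert), with retention at C6, and the phenol is carried as its acetate so the acid cannot acylate itself.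

Step 8
Reactants: 12 (1S,2S,4S,5R,6R)-6-(4-acetoxybenzoyloxy)-2-(tert-butyldimethylsilyloxy)-4-hydroxydauc-7-en-9-one
Product: 14 (1S,2S,4S,5R,6R)-2-acetoxy-6-(4-acetoxybenzoyloxy)-4-hydroxydauc-7-en-9-one, via C2 alcohol 13 (not isolated)
Conditions: HF·pyridine, THF, 0 → 23 °C; then Et3N, Ac2O, DMAP, 23 °C, one flask
Reagents that add atoms: acetic anhydride, CC(=O)OC(C)=O
Why: Fluoride desilylation followed by DMAP-catalysed acetylation in the same flask; the freed secondary C2 hydroxyl is acetylated while the tertiary C4 hydroxyl is not, and no stereocentre is touched.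

Step 9
Reactants: 14 (1S,2S,4S,5R,6R)-2-acetoxy-6-(4-acetoxybenzoyloxy)-4-hydroxydauc-7-en-9-one
Product: 15 (1S,2S,4S,5R,6R)-2-acetoxy-4-hydroxy-6-(4-hydroxybenzoyloxy)dauc-7-en-9-one
Conditions: NH4OAc (8 equiv), MeOH/H2O (4:1), 23 °C
Reagents that add atoms: none
Why: Chemoselective solvolysis of the aryl acetate; phenoxide is a far better leaving group than alkoxide, so the phenolic acetate is cleaved while the C2 alkyl acetate and the C6 benzoate survive.

## Compound list

1 | 4,5-dimethylfuran-2-carbaldehyde | Cc1oc(C=O)cc1C | starting material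
2 | propanal | CCC=O | starting material
3 | (2E)-3-(4,5-dimethylfuran-2-yl)-2-methylprop-2-enal | O=C/C(C)=C/c1cc(C)c(C)o1 | intermediate
4 | 3-methylbutan-2-one | CC(=O)C(C)C | starting material
5 | (5S,6E)-7-(4,5-dimethylfuran-2-yl)-5-hydroxy-2,6-dimethylhept-6-en-3-one | CC(C)C(=O)C[C@H](O)/C(C)=C/c1cc(C)c(C)o1 | intermediate
6 | (5S,6E)-5-(tert-butyldimethylsilyloxy)-7-(4,5-dimethylfuran-2-yl)-2,6-dimethylhept-6-en-3-one | CC(C)C(=O)C[C@H](O[Si](C)(C)C(C)(C)C)/C(C)=C/c1cc(C)c(C)o1 | intermediate
7 | (3Z,6E,8S)-8-(tert-butyldimethylsilyloxy)-3,7,11-trimethyldodeca-3,6-diene-2,5,10-trione | CC(=O)/C(C)=C\C(=O)/C=C(C)/[C@@H](O[Si](C)(C)C(C)(C)C)CC(=O)C(C)C | intermediate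
8 | (6R)-6-[(1S)-1-(tert-butyldimethylsilyloxy)-4-methyl-3-oxopentyl]-2,6-dimethylcyclohept-2-ene-1,4-dione, present as its C4–C5 enolate (SMILES of the neutral ketone) | CC1=CC(=O)C[C@](C)(CC1=O)[C@@H](O[Si](C)(C)C(C)(C)C)CC(=O)C(C)C | intermediate (not isolated)
9 | (1S,2S,4S,5S)-2-(tert-butyldimethylsilyloxy)-4-hydroxydauc-7-ene-6,9-dione; trans-fused | CC(C)(C)[Si](C)(C)O[C@H]1C[C@](O)(C(C)C)[C@H]2C(=O)C=C(C)C(=O)C[C@]12C | intermediate
10 | (1S,2S,4S,5R,6R)-2-(tert-butyldimethylsilyloxy)-4,6-dihydroxydauc-7-en-9-one | CC(C)(C)[Si](C)(C)O[C@H]1C[C@](O)(C(C)C)[C@H]2[C@H](O)C=C(C)C(=O)C[C@]12C | intermediate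
11 | 4-acetoxybenzoic acid | CC(=O)Oc1ccc(cc1)C(=O)O | starting material
12 | (1S,2S,4S,5R,6R)-6-(4-acetoxybenzoyloxy)-2-(tert-butyldimethylsilyloxy)-4-hydroxydauc-7-en-9-one | CC(C)(C)[Si](C)(C)O[C@H]1C[C@](O)(C(C)C)[C@H]2[C@H](OC(=O)c3ccc(OC(C)=O)cc3)C=C(C)C(=O)C[C@]12C | intermediate
13 | (1S,2S,4S,5R,6R)-6-(4-acetoxybenzoyloxy)-2,4-dihydroxydauc-7-en-9-one | O[C@H]1C[C@](O)(C(C)C)[C@H]2[C@H](OC(=O)c3ccc(OC(C)=O)cc3)C=C(C)C(=O)C[C@]12C | intermediate (not isolated)
14 | (1S,2S,4S,5R,6R)-2-acetoxy-6-(4-acetoxybenzoyloxy)-4-hydroxydauc-7-en-9-one | CC(=O)O[C@H]1C[C@](O)(C(C)C)[C@H]2[C@H](OC(=O)c3ccc(OC(C)=O)cc3)C=C(C)C(=O)C[C@]12C | intermediate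
15 | (1S,2S,4S,5R,6R)-2-acetoxy-4-hydroxy-6-(4-hydroxybenzoyloxy)dauc-7-en-9-one | CC(=O)O[C@H]1C[C@](O)(C(C)C)[C@H]2[C@H](OC(=O)c3ccc(O)cc3)C=C(C)C(=O)C[C@]12C | target

## Step count and risk

Total steps: 9. Longest linear sequence: 9 (from 1).

The three steps most likely to fail are steps 5, 4 and 6.

**Step 5 (domino bicyclisation).** The risks are:
- the reversible 5-exo aldol of the C1 enolate onto C5 may hold the material back;
- the 7-endo Michael addition onto a β,β-disubstituted enone is slow;
- once the Michael adduct is protonated, aldol closure from C1 instead of C6, or a cis fusion, becomes possible.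

The fallback makes the kinetic aldol a deliberate intermediate and triggers the ring expansion from its alkoxide. It sets out from 7, which is closed with Na2CO3 in aqueous dioxane at 0 °C to 4-hydroxy-2-methyl-4-[(1E,3S)-3-(tert-butyldimethylsilyloxy)-2,6-dimethyl-5-oxohept-1-enyl]cyclopent-2-en-1-one F1 (both carbinol epimers, which converge). The isolated ketol is then deprotonated at oxygen with KH and 18-crown-6 in THF at 0 °C. Retro-aldol cleavage of the alkoxide gives the C1 potassium enolate regiospecifically, with no free amine or ammonium present. This enolate closes the seven-membered ring by Michael addition, and the C5 enolate is trapped by the C10 ketone before proton transfer (a net two-carbon ring expansion followed by aldol addition). Quenching with acetic acid at −78 °C brings the material back to the route at 9.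

**Step 4 (furan opening).** The risks are attack of the brominating agent on the conjugated alkene, addition of water at C7 instead of the furan carbon, and Z-to-E isomerisation of the enedione. The fallback separates oxidation from unmasking. It sets out from 6, which is methoxylated at the furan by anodic oxidation (graphite anode, Et4NOTs, MeOH, −20 °C). This gives (5S,6E)-5-(tert-butyldimethylsilyloxy)-7-(2,5-dimethoxy-4,5-dimethyl-2,5-dihydrofuran-2-yl)-2,6-dimethylhept-6-en-3-one F2 as a mixture of acetal isomers. Hydrolysis of the bis-acetal with dilute aqueous acetic acid in acetone at 0 °C releases the (Z)-enedione and comes back to the route at 7.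

**Step 6 (directed reduction).** The risks are that the hindered tertiary hydroxyl exchanges onto boron too slowly, or that hydride arrives from outside and gives the C6 epimer or touches the C9 carbonyl. The fallback makes the C6 epimer on purpose and inverts it while installing the ester. It sets out from 9, which is reduced through its boron chelate by external hydride (Et2BOMe, NaBH4, THF/MeOH, −78 °C; the complementary Narasaka–Prasad mode). This gives (1S,2S,4S,5R,6S)-2-(tert-butyldimethylsilyloxy)-4,6-dihydroxydauc-7-en-9-one F3. A Mitsunobu esterification of this alcohol with acid 11 (PPh3, diisopropyl azodicarboxylate, toluene, 0 °C) inverts C6 and comes back to the route at 12, skipping 10.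

Further compounds
F1 | step 5 | 4-hydroxy-2-methyl-4-[(1E,3S)-3-(tert-butyldimethylsilyloxy)-2,6-dimethyl-5-oxohept-1-enyl]cyclopent-2-en-1-one (both carbinol epimers) | CC1=CC(O)(CC1=O)/C=C(C)/[C@@H](O[Si](C)(C)C(C)(C)C)CC(=O)C(C)C
F2 | step 4 | (5S,6E)-5-(tert-butyldimethylsilyloxy)-7-(2,5-dimethoxy-4,5-dimethyl-2,5-dihydrofuran-2-yl)-2,6-dimethylhept-6-en-3-one (acetal isomers) | COC1(C)OC(OC)(C=C1C)/C=C(C)/[C@@H](O[Si](C)(C)C(C)(C)C)CC(=O)C(C)C
F3 | step 6 | (1S,2S,4S,5R,6S)-2-(tert-butyldimethylsilyloxy)-4,6-dihydroxydauc-7-en-9-one | CC(C)(C)[Si](C)(C)O[C@H]1C[C@](O)(C(C)C)[C@H]2[C@@H](O)C=C(C)C(=O)C[C@]12C
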